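**Retrosynthetic overview** (labdane numbering: ring A = C1–C5/C10, ring B = C5–C10, side chain C11–C15 on C9)
1. The C15–O acyl bond is cut last (selective ester formation). The C9–C11 bond is cut next: alkyllithium addition to a C9 ketone, oxidative 1,3-transposition, dissolving-metal reduction and triflate reduction give C9–H and the C7=C8 alkene.
2. Ring A is cut at C2–C3, C10–C1 and C4–C5 together: a three-component Michael/Michael/Dieckmann annulation of methyl isobutyrate (C3, C4, both C4 methyls), 6-methyl-(S)-carvone (ring B) and methyl acrylate (C1, C2), closed by attack of C2 on C3.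
3. Enabling feature: C3 is a carbinol carbon between the quaternary gem-dimethyl C4 and the C2 methylene, and C10 is a quaternary methyl-bearing carbon between C5 and C9. At the ester/ketone level, C3/C4 is an isobutyrate (nucleophilic at C4, non-enolisable electrophile at C3) and C10 is the α-carbon of a C9 enone whose β-carbon is C5.
4. Stereochemistry: the one bought stereocentre (carvone, at C7) relays to C5 and C10 in the key step, then to C3 (equatorial hydride delivery) and C9 (axial protonation). C7 is erased when its isopropenyl group is fragmented to the C7=C8 alkene.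
5. Ring order: ring B is bought, ring A is formed in step 2; the (E)-C13=C14 unit is made separately by carboalumination and joined in step 11.

Key step: step 2

Assumption: (S)-3-methylpentanoic acid is bought as the single enantiomer, and 2 is carried on as its C8 epimer mixture because C8 becomes sp2 in step 6.

**Step 1**
Reactants: 1 (S)-(+)-carvone
Product: 2 6-methylcarvone (C8 epimer mixture)
Conditions: LiN(i-Pr)2, THF, −78 °C; MeI, −78 → 0 °C
Reagents that add atoms: iodomethane, CI
Why: Kinetic deprotonation of the cross-conjugated enone at the α′-carbon (the future C8) and C-methylation of the enolate is the standard α′-alkylation of carvone; the new C8 centre forms as an epimer mixture that does not matter because C8 becomes sp2 in step 6.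

**Step 2**
Reactants: 2 6-methylcarvone; 3 methyl isobutyrate; 4 methyl acrylate
Product: 8 trans-fused bicyclic β-keto ester, via lithium isobutyrate enolate 5 (not isolated), via ring B ketone enolate 6 (not isolated), via ester enolate 7 (not isolated)
Conditions: 3, LiN(i-Pr)2, THF, −78 °C; 2, DMPU, −78 → −30 °C; 4, −78 °C → rt; AcOH
Reagents that add atoms: none
Why: LiN(i-Pr)2 converts 3 into the tetrasubstituted ester enolate 5, which should add in Michael fashion to C5 of enone 2 by axial attack on the face opposite the C7 isopropenyl group, so that the bought C7 stereocentre sets C5 and leaves the regiodefined C9/C10 enolate 6; 6 then adds to methyl acrylate on the face anti to the new, pseudoaxial C5 substituent (A(1,2) strain), which creates the quaternary C10 centre with C1 trans to C4 and gives ester enolate 7. Enolate 7 closes ring A by Dieckmann (Claisen) attack of C2 on the non-enolisable C3 ester carbonyl, a 6-(enolexo)-exo-trig closure that the trans-diequatorial C1 and C4 arms reach without strain and that is driven by loss of methoxide and deprotonation of the β-keto ester. The closest known reaction types are the Michael–Michael–ring-closure (MIMIRC) annulations of enolates with two acceptors and the one-pot double Michael–Dieckmann synthesis of cyclohexanone β-keto esters. New stereocentres: C5 (set by C7, trans), C10 (set by C5, anti alkylation), C2 (uncontrolled, removed in step 3); the C8 epimers are carried on. The step needs 1,4- over 1,2-addition of 5, which the hindered α,α-disubstituted enolate and DMPU should secure, and a single productive ring closure, which is secured because only C2 attack on C3 gives an enolisable β-dicarbonyl that is drained as its enolate, whereas acylations through C8 are reversible and closure of C2 on C9 would give a four-membered ring.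

**Step 3**
Reactants: 8 bicyclic β-keto ester
Product: 9 trans-decalin-3,9-dione
Conditions: LiCl, H2O, DMSO, 150 °C
Reagents that add atoms: none
Why: Krapcho dealkoxycarbonylation removes the C2 ester under neutral conditions that should leave the isopropenyl group and both ketones untouched; the uncontrolled C2 centre disappears and no new stereocentre forms.

**Step 4**
Reactants: 9 trans-decalin-3,9-dione
Product: 10 3-hydroxy-9-ketone (C3–OH axial)
Conditions: LiBH(s-Bu)3, THF, −78 °C; H2O
Reagents that add atoms: none
Why: The bulky hydride should reduce only the C3 ketone (one free α-methylene side) and not the C9 ketone (flanked by quaternary C10 and tertiary C8), and it attacks C3 along the equatorial trajectory, so the new C3–OH is axial (cis to C5–H), as in trialkylborohydride reductions of 4,4-dimethyl-3-keto terpenoids.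

**Step 5**
Reactants: 10 3-hydroxy-9-ketone
Product: 11 C3 tert-butyldimethylsilyl ether
Conditions: TBSOTf, 2,6-lutidine, CH2Cl2, −78 → 0 °C
Reagents that add atoms: tert-butyldimethylsilyl triflate, CC(C)(C)[Si](C)(C)OS(=O)(=O)C(F)(F)F
Why: Silylation of the hindered axial alcohol with the silyl triflate and a hindered base (standard TBS protection) shields C3–OH from the organolithium and the chromate oxidant used later; no stereocentre is touched.

**Step 6**
Reactants: 11 C3 silyl ether
Product: 13 bicyclic C9-keto C7=C8 enone, via methoxy hydroperoxide 12 (not isolated)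
Conditions: O3, CH2Cl2/MeOH, −78 °C; Cu(OAc)2·H2O, FeSO4·7H2O, MeOH, −20 °C → rt; DBU, CH2Cl2, rt
Reagents that add atoms: none
Why: Schreiber fragmentation: ozone cleaves the only C=C bond, methanol traps the carbonyl oxide as 12, FeSO4 reduces the O–O bond to an alkoxy radical that loses methyl acetate by β-scission, Cu(OAc)2 oxidises the C7 radical to the alkene and DBU moves any C6=C7 isomer into conjugation, so both C8 epimers should converge on one enone and the carvone stereocentre at C7 is erased after use.

**Step 7**
Reactants: 14 4-(tert-butyldimethylsilyloxy)but-1-yne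
Product: 16 (E)-5-(tert-butyldimethylsilyloxy)-3-methylpent-2-en-1-ol, via alkenylalane 15 (not isolated)
Conditions: Me3Al, Cp2ZrCl2 (cat.), CH2Cl2, 0 °C → rt; n-BuLi, THF, −78 °C; (CH2O)n, rt
Reagents that add atoms: trimethylaluminium, C[Al](C)C; formaldehyde (as paraformaldehyde), C=O
Why: Negishi zirconium-catalysed carboalumination adds CH3 and Al syn across the terminal alkyne with the methyl on the internal carbon, and the derived alanate is hydroxymethylated with retention, which fixes the (E)-C13=C14 geometry.

**Step 8**
Reactants: 16 allylic alcohol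
Product: 17 bis-silyl ether (C15 triisopropylsilyl, C11 tert-butyldimethylsilyl)
Conditions: TIPSCl, imidazole, DMF, rt
Reagents that add atoms: chlorotriisopropylsilane, CC(C)[Si](Cl)(C(C)C)C(C)C
Why: Standard silylation of the primary allylic alcohol; the triisopropylsilyl group carries no aryl rings and should therefore survive the dissolving-metal step.

**Step 9**
Reactants: 17 bis-silyl ether
Product: 18 (E)-3-methyl-5-(triisopropylsilyloxy)pent-3-en-1-ol
Conditions: PPTS, MeOH, rt
Reagents that add atoms: none
Why: Under mild acid-catalysed methanolysis a primary tert-butyldimethylsilyl ether is cleaved far faster than a triisopropylsilyl ether, so only the homoallylic oxygen should be unmasked (selective desilylation).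

**Step 10**
Reactants: 18 homoallylic alcohol
Product: 19 (E)-5-iodo-3-methylpent-2-enyl triisopropylsilyl ether
Conditions: I2, PPh3, imidazole, CH2Cl2, 0 °C
Reagents that add atoms: iodine, II
Why: Garegg–Samuelsson (Appel-type) iodination displaces the alkoxyphosphonium ion by SN2 at the primary carbon without touching the allylic silyl ether or the alkene geometry.

**Step 11**
Reactants: 19 homoallylic iodide; 13 bicyclic enone
Product: 21 tertiary allylic alcohol (C9 epimers), via alkyllithium 20 (not isolated)
Conditions: 19, t-BuLi (2 equiv), Et2O/pentane, −78 °C; 13, −78 → 0 °C; H2O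
Reagents that add atoms: none
Why: Iodine–lithium exchange gives the primary alkyllithium 20, which should add 1,2 to the hindered C9 carbonyl (organolithium addition to an enone); the configuration of the new carbinol C9 does not matter because C9 becomes sp2 in step 12.

**Step 12**
Reactants: 21 tertiary allylic alcohol
Product: 22 transposed enone (C7 ketone, C8=C9)
Conditions: pyridinium chlorochromate [C5H5NH][CrO3Cl], 4 Å molecular sieves, CH2Cl2, rt
Reagents that add atoms: pyridinium chlorochromate, [O-][Cr](=O)(=O)Cl.c1cc[nH+]cc1
Why: Babler–Dauben oxidative 1,3-transposition: the tertiary allylic chromate ester undergoes [3,3] shift to C7 and is oxidised there, which should give the C7 ketone conjugated with the tetrasubstituted C8=C9 bond and funnel both C9 carbinol epimers into one enone.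

**Step 13**
Reactants: 22 transposed enone
Product: 24 enol triflate (C7–OTf, C7=C8), via lithium enolate 23 (not isolated)
Conditions: Li, NH3(l)/THF, t-BuOH (1 equiv), −78 °C; isoprene; NH3 off; PhNTf2, THF, 0 °C → rt
Reagents that add atoms: N-phenylbis(trifluoromethanesulfonimide), O=S(=O)(N(c1ccccc1)S(=O)(=O)C(F)(F)F)C(F)(F)F
Why: Dissolving-metal conjugate reduction should protonate the β-carbon C9 axially, which places the side chain equatorial (cis to the C10 methyl, trans to C1), and leaves the regiodefined C7/C8 enolate 23, which PhNTf2 traps on oxygen (reductive enolate trapping).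

**Step 14**
Reactants: 24 enol triflate
Product: 25 bis-silyl ether of the 7,13-diene-3,15-diol
Conditions: Pd(OAc)2 (cat.), PPh3, HCO2H, n-Bu3N, DMF, 60 °C
Reagents that add atoms: none
Why: Palladium-catalysed formate reduction of the enol triflate (oxidative addition to zerovalent palladium, formate exchange, decarboxylation, C–H reductive elimination) should replace OTf by H with the C7=C8 bond kept in place and the other alkene and the silyl ethers untouched.

**Step 15**
Reactants: 25 bis-silyl ether
Product: 26 3,15-diol
Conditions: Bu4NF, THF, 50 °C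
Reagents that add atoms: none
Why: Fluoride cleaves both silyl ethers by Si–F bond formation, the hindered axial C3 ether needing the higher temperature; no stereocentre is affected.

**Step 16**
Reactants: 26 3,15-diol; 27 (S)-3-methylpentanoic acid
Product: 28 target ester CNP0307530.1
Conditions: DCC, DMAP (cat.), CH2Cl2, 0 °C
Reagents that add atoms: none
Why: Steglich esterification should acylate the unhindered primary allylic C15–OH selectively, since the axial C3–OH next to the C4 gem-dimethyl group reacts far more slowly, and the β-stereocentre of 27 cannot epimerise under these conditions.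

**Compound list**
1 | (S)-(+)-carvone, (5S)-2-methyl-5-(prop-1-en-2-yl)cyclohex-2-en-1-one | O=C1C[C@@H](C(C)=C)CC=C1C | starting material
2 | 6-methylcarvone, (5S)-2,6-dimethyl-5-(prop-1-en-2-yl)cyclohex-2-en-1-one, both C6 epimers (ring carbons 1–6 become C9, C10, C5, C6, C7, C8) | O=C1C(C)[C@@H](C(C)=C)CC=C1C | intermediate
3 | methyl isobutyrate | COC(=O)C(C)C | starting material
4 | methyl acrylate | C=CC(=O)OC | starting material
5 | lithium enolate of methyl isobutyrate | [Li]OC(OC)=C(C)C | intermediate
6 | ring B lithium enolate (C9–OLi, C9=C10) with C(CH3)2CO2CH3 on C5 trans to the C7 isopropenyl group | [Li]OC1=C(C)[C@@H](C(C)(C)C(=O)OC)C[C@H](C(C)=C)C1C | intermediate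
7 | lithium ester enolate of the keto diester: C10 quaternary (CH3 and CH2CH=C(OCH3)OLi), C1 trans to C4 | O=C1C(C)[C@@H](C(C)=C)C[C@H](C(C)(C)C(=O)OC)[C@@]1(C)CC=C(OC)O[Li] | intermediate
8 | trans-fused bicyclic β-keto ester: C3 and C9 ketones, CO2CH3 on C2, gem-dimethyl C4, isopropenyl on C7 (cis to C5–H), CH3 on C8 and C10, C5–H trans to C10–CH3 | O=C1C(C)[C@@H](C(C)=C)C[C@@H]2C(C)(C)C(=O)C(C(=O)OC)C[C@@]12C | intermediate
9 | trans-decalin-3,9-dione (as 8 without the C2 ester) | O=C1C(C)[C@@H](C(C)=C)C[C@@H]2C(C)(C)C(=O)CC[C@@]12C | intermediate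
10 | 3-hydroxy-9-ketone, C3–OH axial (cis to C5–H, trans to C10–CH3) | O=C1C(C)[C@@H](C(C)=C)C[C@@H]2C(C)(C)[C@@H](O)CC[C@@]12C | intermediate
11 | C3 tert-butyldimethylsilyl ether of 10 | O=C1C(C)[C@@H](C(C)=C)C[C@@H]2C(C)(C)[C@@H](O[Si](C)(C)C(C)(C)C)CC[C@@]12C | intermediate
12 | methoxy hydroperoxide: C7 carries C(CH3)(OCH3)OOH | O=C1C(C)[C@@H](C(C)(OC)OO)C[C@@H]2C(C)(C)[C@@H](O[Si](C)(C)C(C)(C)C)CC[C@@]12C | intermediate
13 | bicyclic enone: C9 ketone conjugated with C7=C8 (C8–CH3), C3–OTBS axial | O=C1C(C)=CC[C@@H]2C(C)(C)[C@@H](O[Si](C)(C)C(C)(C)C)CC[C@@]12C | intermediate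
14 | 4-(tert-butyldimethylsilyloxy)but-1-yne | C#CCCO[Si](C)(C)C(C)(C)C | starting material
15 | (E)-alkenyl(dimethyl)alane from syn carboalumination | C[Al](C)/C=C(\C)CCO[Si](C)(C)C(C)(C)C | intermediate
16 | (E)-5-(tert-butyldimethylsilyloxy)-3-methylpent-2-en-1-ol | OC/C=C(\C)CCO[Si](C)(C)C(C)(C)C | intermediate
17 | (E)-3-methylpent-2-ene-1,5-diol 1-triisopropylsilyl 5-tert-butyldimethylsilyl ether | CC(C)[Si](C(C)C)(C(C)C)OC/C=C(\C)CCO[Si](C)(C)C(C)(C)C | intermediate
18 | (E)-3-methyl-5-(triisopropylsilyloxy)pent-3-en-1-ol | CC(C)[Si](C(C)C)(C(C)C)OC/C=C(\C)CCO | intermediate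
19 | (E)-5-iodo-3-methylpent-2-enyl triisopropylsilyl ether | CC(C)[Si](C(C)C)(C(C)C)OC/C=C(\C)CCI | intermediate
20 | (E)-3-methyl-5-(triisopropylsilyloxy)pent-3-enyllithium | CC(C)[Si](C(C)C)(C(C)C)OC/C=C(\C)CC[Li] | intermediate
21 | tertiary allylic alcohol: C9 carries OH and the C11–C15 chain (C9 epimers), C7=C8 | CC(C)[Si](C(C)C)(C(C)C)OC/C=C(\C)CCC1(O)C(C)=CC[C@@H]2C(C)(C)[C@@H](O[Si](C)(C)C(C)(C)C)CC[C@@]12C | intermediate
22 | transposed enone: C7 ketone, C8=C9 with the side chain on C9 | CC(C)[Si](C(C)C)(C(C)C)OC/C=C(\C)CCC1=C(C)C(=O)C[C@@H]2C(C)(C)[C@@H](O[Si](C)(C)C(C)(C)C)CC[C@@]12C | intermediate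
23 | lithium enolate (C7–OLi, C7=C8), C9–H set, side chain cis to C10–CH3 | CC(C)[Si](C(C)C)(C(C)C)OC/C=C(\C)CC[C@@H]1C(C)=C(O[Li])C[C@@H]2C(C)(C)[C@@H](O[Si](C)(C)C(C)(C)C)CC[C@@]12C | intermediate
24 | enol triflate (C7–OTf, C7=C8) | CC(C)[Si](C(C)C)(C(C)C)OC/C=C(\C)CC[C@@H]1C(C)=C(OS(=O)(=O)C(F)(F)F)C[C@@H]2C(C)(C)[C@@H](O[Si](C)(C)C(C)(C)C)CC[C@@]12C | intermediate
25 | 3-O-TBS, 15-O-TIPS ether of the (13E)-7,13-diene-3,15-diol | CC(C)[Si](C(C)C)(C(C)C)OC/C=C(\C)CC[C@@H]1C(C)=CC[C@@H]2C(C)(C)[C@@H](O[Si](C)(C)C(C)(C)C)CC[C@@]12C | intermediate
26 | (3S,5S,9R,10S,13E)-labda-7,13-diene-3,15-diol (ent-labdane series, C3–OH axial) | OC/C=C(\C)CC[C@@H]1C(C)=CC[C@@H]2C(C)(C)[C@@H](O)CC[C@@]12C | intermediate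
27 | (S)-3-methylpentanoic acid | CC[C@H](C)CC(=O)O | starting material
28 | CNP0307530.1, 15-[(S)-3-methylpentanoate] of diol 26 | CC[C@H](C)CC(=O)OC/C=C(\C)CC[C@@H]1C(C)=CC[C@@H]2C(C)(C)[C@@H](O)CC[C@@]12C | target

**Step count and risks**
Total: 16 steps. Longest linear sequence: 12 steps (steps 1–6 and 11–16); the side-chain branch (steps 7–10) joins at step 11.

Steps most likely to fail:

1. Step 2. The first Michael stage may suffer competing 1,2-addition or proton transfer (α′/γ deprotonation of 2 by the ester enolate), and the Claisen closure onto the hindered α,α-dimethyl ester may stall. Fallback from 2: a Mukaiyama–Michael addition of the commercial ketene silyl acetal Me2C=C(OMe)OSiMe3 (TMSOTf cat., CH2Cl2, −78 °C) should give the trimethylsilyl enol ether F1 with the same trans relationship at C5/C7. MeLi (THF, 0 °C) would liberate the lithium enolate regiospecifically; methyl acrylate at −78 °C and a cold AcOH quench would give the keto diester F2. A separate thermodynamic Dieckmann condensation (NaOMe, MeOH/toluene, reflux) would return to 8.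

2. Step 6. The copper-mediated oxidation of the C7 radical may give poor positional control or over-oxidation, and peroxide intermediates may decompose unproductively. Fallback from 11: ozonolysis in CH2Cl2/MeOH followed by Ac2O, Et3N and DMAP (Criegee rearrangement, C7 migrating to oxygen with retention) should give the β-acetoxy ketone F3. DBU in CH2Cl2 would then eliminate acetic acid by an E1cB path that can only give the conjugated enone 13.

3. Step 13. The allylic C–O bond may be cleaved reductively or the substrate over-reduced under dissolving-metal conditions, and the enolate may equilibrate before O-sulfonylation. Fallback from 22: copper hydride conjugate hydrosilylation ([(Ph3P)CuH]6 cat., PhMe2SiH, toluene, rt) should deliver hydride to C9 from the face away from the axial C10 methyl group and give the dimethylphenylsilyl enol ether F4. MeLi (THF, 0 °C) followed by PhNTf2 would convert it into triflate 24.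

**Further compounds**
F1 | step 2 | trimethylsilyl enol ether of the conjugate adduct (C9–OSiMe3, C9=C10, C(CH3)2CO2CH3 on C5 trans to the C7 isopropenyl) | C[Si](C)(C)OC1=C(C)[C@@H](C(C)(C)C(=O)OC)C[C@H](C(C)=C)C1C
F2 | step 2 | keto diester (C10 quaternary with CH3 and CH2CH2CO2CH3, C1 trans to C4) | O=C1C(C)[C@@H](C(C)=C)C[C@H](C(C)(C)C(=O)OC)[C@@]1(C)CCC(=O)OC
F3 | step 6 | β-acetoxy ketone (C7–OAc in place of the isopropenyl group, retention) | O=C1C(C)[C@@H](OC(C)=O)C[C@@H]2C(C)(C)[C@@H](O[Si](C)(C)C(C)(C)C)CC[C@@]12C
F4 | step 13 | dimethylphenylsilyl enol ether (C7–OSiMe2Ph, C7=C8, C9–H set) | CC(C)[Si](C(C)C)(C(C)C)OC/C=C(\C)CC[C@@H]1C(C)=C(O[Si](C)(C)c3ccccc3)C[C@@H]2C(C)(C)[C@@H](O[Si](C)(C)C(C)(C)C)CC[C@@]12C
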